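## Structural features

The target is a flavone: benzene ring A is fused along C4a–C8a to the 4-pyranone ring C (O1, C2=C3, C4=O), and the 2,5-dihydroxy-4-methoxyphenyl ring B is attached to C2 through the C2–C1' single bond. Ring A carries no hydrogen: 5-OH, 6-OMe, 7-OH and 8-OMe alternate around it, and C3 of ring C bears a fourth methoxy group, so eight oxygen substituents of two kinds have to be told apart. The molecule has no stereocentre; C2 and C3 are neighbouring sp3 centres only in intermediates, and both are flattened again before the end. The fragile parts are the hydroquinone-type ring B (2',5'-dihydroxy, easily oxidised to a quinone) and the electron-rich ring A phenols, of which 5-OH is chelated to the C4 carbonyl; all four phenols therefore stay benzylated until the last step. The real difficulty is twofold: the strict alternation of hydroxy and methoxy groups on a hexasubstituted ring A, and the construction of ring C on a ring A carbon flanked by two oxygen substituents. The key step exploits that C3 (enol ether carbon) and C4 (ketone carbon) of ring C are adjacent oxygenated carbons. This is the oxidised form of an acyloin between the formyl carbon on ring A and a formyl group at C3, so that O1–C2 can be a plain ether bond made earlier.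

## Logic of the disconnections

17 to 16: the four O–CH2Ph bonds are cut. All free phenols, including the oxidation-prone hydroquinone of ring B, then appear only in the final operation. The forward step must cleave four aryl benzyl ethers without reducing C2=C3 or the C4 carbonyl.

16 to 15: the O–CH3 bond at C3 is cut. This exposes the 3-hydroxy-4-pyranone, which is the enol tautomer of a 1,2-dione and therefore the oxidation product of an acyloin. The forward methylation needs O5 and O7 to be masked, which the benzyl ethers provide.

15 to 13 (through 14): no skeletal bond is cut; the C2=C3 unsaturation is removed and C3 is lowered to a carbinol. This reveals the acyloin C3(OH)–C4(=O). The forward oxidant must act on the carbinol and leave the benzyl ethers and the two free positions of ring B (C3', C6') alone, which is why an iodine-based dehydrogenation is avoided.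

13 to 12: the C3–C4 bond is cut, the acyloin retron. Ring C opens to a chain whose two ends are formyl groups, one on ring A and one at C3. The demand on the forward step is chemoselectivity. The two formyl groups are not interchangeable as acyl donors: an acyl-anion equivalent at C3 would have the ring A aryloxide on the adjacent carbon and could expel it, breaking O1–C2. The ring A formyl group must therefore be the donor, and the catalyst is chosen for that. No stereocontrol is needed.

12 to 11 to 10: only oxidation levels change. The alpha-aryl-alpha-aryloxy aldehyde is too labile to carry through several steps, so C3 is stored as an ester and C4 as the robust aryl aldehyde. Both are reduced together and then oxidised together. The forward oxidation must be free of base and water, and 12 must be used at once.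

10 to 4 plus 9: the O1–C2 ether bond is cut. This divides the molecule into a ring A half and a ring B half of similar size, the convergent point of the plan. The forward step is O-alkylation of a hindered, hydrogen-bonded phenol by a secondary benzylic alpha-bromo ester, and it must not trigger aldol closure onto the formyl group.

9 to 8 to 6 plus 7, and 6 to 5: the C–Br bond is traced to C–OH, then the C1'–C2 bond is cut as a Friedel–Crafts hydroxyalkylation. 7 delivers C2 and C3 at the right oxidation levels in one step. The forward step must attack 6 only para to its methoxy group and must stop after one arylation.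

4 to 3 to 2 to 1: the two C–OMe bonds at C3 and C5 of the benzaldehyde are traced to C–Br and then to C–H, and two benzyl ethers are removed. 1 already holds the formyl carbon and the three phloroglucinol oxygens in the right places. The forward steps need a dibenzylation that leaves the chelated ortho hydroxyl free, and a bromide-to-methoxide exchange at two hindered positions.

## Other disconnections considered

Alternative 1: Ring B is cut at C5'–C6', C1'–C2' and C2'–C3' and is built last on a finished ring A/ring C unit. In the forward direction the alkyne 5,7-bis(benzyloxy)-2-ethynyl-3,6,8-trimethoxy-4H-chromen-4-one A2 would be heated in THF with the Fischer carbene complex pentacarbonyl[methoxy(1-methoxyethenyl)carbene]chromium A3, a complex of zerovalent chromium. The alkyne of A2 should insert into the chromium–carbon double bond of A3, one carbonyl ligand of A3 should follow, and electrocyclisation of the resulting dienylketene should close ring B to give 5,7-bis(benzyloxy)-2-(2-hydroxy-4,5-dimethoxyphenyl)-3,6,8-trimethoxy-4H-chromen-4-one A1. In its favour, the benzannulation places the new hydroxyl next to the larger alkyne substituent, so the 2'-OH of A1 emerges free and distinct from every other oxygen. C2 never becomes a stereocentre and no labile aldehyde is handled. On these points the alternative is the equal or the better of the chosen plan. Against it here, the former carbene carbon of A3 becomes C5' of A1 and carries a methoxy group, whereas the target needs 5'-OH next to 4'-OMe. Two neighbouring aryl methyl ethers offer no handle for selective cleavage, so A3 would have to be replaced by a carbene complex with a removable O-substituent, which would have to be worked out. A2 already contains the whole hexasubstituted ring A and the 3-methoxychromone, so the hard part is only moved into the synthesis of A2, with a 2-alkynylation added. A2 is also an electron-poor alkyne, the class in which furan formation and cyclopentannulation compete with benzannulation, and A3 is consumed in stoichiometric amount. In comparison, this is a metal-templated assembly of three bonds against an organocatalytic closure of one. Structurally it solves ring B and leaves ring A and ring C open, the reverse of the chosen plan, and in step count it is expected to be longer.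

Alternative 2: Ring C is cut at C4a–C4, C4–C3 and O1–C2, which gives three components. In the forward direction 2-iodo-4,6-dimethoxybenzene-1,3,5-triyl triacetate A5, 1,4-bis(benzyloxy)-2-ethynyl-5-methoxybenzene A6 and carbon monoxide A7 would be combined under PdCl2(PPh3)2 in Et2NH. Oxidative addition of zerovalent palladium into the C–I bond of A5, insertion of A7 and coupling with the terminal alkyne A6 should give an ynone. The amine should then cleave the acetates, and a freed ortho phenoxide should add to the ynone in a 6-endo closure to give 2-[2,5-bis(benzyloxy)-4-methoxyphenyl]-5,7-dihydroxy-6,8-dimethoxy-4H-chromen-4-one A4. In its favour, this is the most convergent of all the plans and forms three bonds in one operation. A5 is symmetric, so either ortho oxygen closes the ring to the same product; A6 is a simple arylalkyne and A7 is the cheapest possible source of C4. No stereocentre and no sensitive aldehyde arise. In convergence and in step count up to the bicyclic core it is better than the chosen plan, and the ring closure rests on a well-established palladium cycle between the zerovalent and the divalent state. Against it here, A4 has hydrogen at C3. The 3-methoxy group would have to be added afterwards by oxidation at C3 of an electron-rich chromone, after reprotection of 5-OH and 7-OH, which adds several steps and a delicate oxidation. The iodide of A5 lies between two ortho oxygens on an electron-rich ring, which should slow oxidative addition and the uptake of A7. Direct coupling of A5 with A6 without incorporation of A7, and 5-exo closure to an aurone, would compete. A7 is a toxic gas that calls for pressure equipment, and the freed ring A phenols of A4 are air-sensitive in amine. In comparison, the chosen plan carries the C3 oxygen from the start, because the acyloin delivers 3-OH directly. That structural advantage is expected to outweigh the shorter core assembly of this alternative.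

Alternative 3: Ring C is cut at O1–C8a. In the forward direction the diketone 1-[4-(benzyloxy)-2,6-dibromo-3,5-dimethoxyphenyl]-3-[2,5-bis(benzyloxy)-4-methoxyphenyl]-2-methoxypropane-1,3-dione A9 would be treated with CuI, 1,10-phenanthroline and Cs2CO3. The enolate oxygen of the ring B ketone of A9 should displace one of the two equivalent ortho bromides to give 7-(benzyloxy)-2-[2,5-bis(benzyloxy)-4-methoxyphenyl]-5-bromo-3,6,8-trimethoxy-4H-chromen-4-one A8. In its favour, ring A of A9 would come from a symmetric building block that already carries the 6- and 8-methoxy groups and O7, so no methoxide exchange is needed; on this point it is better than the chosen plan. The 3-methoxy group is already present in A9, symmetry removes any regiochemical question, and no stereocentre or aldehyde appears. Against it here, A8 still has bromine at C5, which must be turned into hydroxyl by a second C–O bond formation at a crowded position. Assembly of A9 needs acyl transfer to or from a carbonyl shielded by two ortho bromines, and C-arylation of the enolate of A9 or reductive loss of bromine are possible side paths. In comparison, both plans close ring C next to a heteroatom, here by a metal-mediated C–O bond and in the chosen plan by an organocatalytic C–C bond. The step counts are expected to be about equal. The chosen plan is preferred because its ring A building block is reached by simple aromatic chemistry and its ring closure creates the C3 oxygen function itself.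

Key step: step 10

Assumption: C2 (and C3 where it is sp3) is racemic in every intermediate, and these compounds are drawn without configuration, because the target has no stereocentre.

## Route

Step 1
Reactants: 1 2,4,6-trihydroxybenzaldehyde
Product: 2 4,6-bis(benzyloxy)-2-hydroxybenzaldehyde
Conditions: BnBr (2.1 equiv), K2CO3 (2.2 equiv), DMF, 0 °C to rt
Reagents that add atoms: benzyl bromide, BrCc1ccccc1
Why: Williamson etherification; the 4-OH (para to the formyl group, most acidic, not hydrogen-bonded) and one ortho OH should react, while the last ortho OH stays locked in a hydrogen bond to the carbonyl oxygen and is the least nucleophilic. Under- and over-benzylated material is separable.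

Step 2
Reactants: 2 4,6-bis(benzyloxy)-2-hydroxybenzaldehyde
Product: 3 4,6-bis(benzyloxy)-3,5-dibromo-2-hydroxybenzaldehyde
Conditions: NBS (2.1 equiv), MeCN, 0 °C to rt, dark
Reagents that add atoms: N-bromosuccinimide, O=C1CCC(=O)N1Br
Why: Electrophilic aromatic bromination; C3 and C5 are the only free ring positions and each is ortho or para to three oxygen donors, so two equivalents should brominate both. Ionic conditions leave the benzylic CH2 groups untouched.

Step 3
Reactants: 3 4,6-bis(benzyloxy)-3,5-dibromo-2-hydroxybenzaldehyde
Product: 4 4,6-bis(benzyloxy)-2-hydroxy-3,5-dimethoxybenzaldehyde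
Conditions: NaOMe (excess, 25 % in MeOH), CuBr (20 mol %), DMF, 100 °C; then dilute HCl
Reagents that add atoms: sodium methoxide, C[O-].[Na+]
Why: Ullmann-type copper-mediated exchange of aryl bromide for methoxide, the reaction type that turns bromohydroxybenzaldehydes into their methoxy analogues. The substrate reacts as its phenoxide, which shields the formyl group from methoxide and assists the exchange at the neighbouring C3.

Step 4
Reactants: 5 methoxyhydroquinone (2-methoxybenzene-1,4-diol)
Product: 6 1,4-bis(benzyloxy)-2-methoxybenzene
Conditions: BnBr (2.3 equiv), K2CO3, DMF, 60 °C, N2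
Reagents that add atoms: benzyl bromide, BrCc1ccccc1
Why: Double Williamson etherification of both phenols; the inert atmosphere keeps the hydroquinone dianion from oxidising to the quinone.

Step 5
Reactants: 6 1,4-bis(benzyloxy)-2-methoxybenzene, 7 ethyl glyoxylate
Product: 8 ethyl 2-[2,5-bis(benzyloxy)-4-methoxyphenyl]-2-hydroxyacetate (racemic)
Conditions: 7 (1.5 equiv, freshly cracked), Yb(OTf)3 (10 mol %), CH2Cl2, 0 °C to rt
Reagents that add atoms: none
Why: Lewis-acid-catalysed Friedel–Crafts hydroxyalkylation; the carbon para to the methoxy group and ortho to a benzyloxy group is the most nucleophilic and least hindered position of 6. A mild lanthanide triflate should spare the benzyl ethers; the new carbinol centre is formed racemic.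

Step 6
Reactants: 8 ethyl 2-[2,5-bis(benzyloxy)-4-methoxyphenyl]-2-hydroxyacetate (racemic)
Product: 9 ethyl 2-[2,5-bis(benzyloxy)-4-methoxyphenyl]-2-bromoacetate (racemic)
Conditions: CBr4, PPh3, CH2Cl2, 0 °C
Reagents that add atoms: carbon tetrabromide, BrC(Br)(Br)Br
Why: Appel reaction; the neutral conditions should convert the activated benzylic alpha-hydroxy ester into the bromide without acid that could attack the benzyl ethers. 9 is used without storage.

Step 7
Reactants: 4 4,6-bis(benzyloxy)-2-hydroxy-3,5-dimethoxybenzaldehyde, 9 ethyl 2-[2,5-bis(benzyloxy)-4-methoxyphenyl]-2-bromoacetate (racemic)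
Product: 10 ethyl 2-[3,5-bis(benzyloxy)-2-formyl-4,6-dimethoxyphenoxy]-2-[2,5-bis(benzyloxy)-4-methoxyphenyl]acetate (racemic)
Conditions: K2CO3, DMF, rt
Reagents that add atoms: none
Why: Williamson O-alkylation (SN2 at an alpha-bromo ester) that makes O1–C2; the phenoxide of 4 has no free ring carbon, so only O-alkylation is possible. Room temperature and a carbonate base should keep the product from aldol closure onto the formyl group.

Step 8
Reactants: 10 ethyl 2-[3,5-bis(benzyloxy)-2-formyl-4,6-dimethoxyphenoxy]-2-[2,5-bis(benzyloxy)-4-methoxyphenyl]acetate (racemic)
Product: 11 2-[3,5-bis(benzyloxy)-2-(hydroxymethyl)-4,6-dimethoxyphenoxy]-2-[2,5-bis(benzyloxy)-4-methoxyphenyl]ethan-1-ol (racemic)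
Conditions: LiAlH4, THF, 0 °C; quench Na2SO4·10H2O
Reagents that add atoms: none
Why: Hydride reduction of ester and aldehyde to the diol brings C3 and C4 to the same oxidation level, so both can be oxidised in one operation. The neutral quench protects the very electron-rich benzylic alcohol from ionisation.

Step 9
Reactants: 11 2-[3,5-bis(benzyloxy)-2-(hydroxymethyl)-4,6-dimethoxyphenoxy]-2-[2,5-bis(benzyloxy)-4-methoxyphenyl]ethan-1-ol (racemic)
Product: 12 4,6-bis(benzyloxy)-2-[1-(2,5-bis(benzyloxy)-4-methoxyphenyl)-2-oxoethoxy]-3,5-dimethoxybenzaldehyde (racemic)
Conditions: Dess–Martin periodinane (2.6 equiv), pyridine, CH2Cl2, 0 °C to rt; used at once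
Reagents that add atoms: none
Why: Dess–Martin oxidation of both primary alcohols; an excess of oxidant from the start should outrun hemiacetal formation between the first aldehyde and the remaining alcohol. The buffered, water-free medium avoids enolisation of the new alpha-aryl aldehyde.

Step 10
Reactants: 12 4,6-bis(benzyloxy)-2-[1-(2,5-bis(benzyloxy)-4-methoxyphenyl)-2-oxoethoxy]-3,5-dimethoxybenzaldehyde (racemic)
Product: 13 5,7-bis(benzyloxy)-2-[2,5-bis(benzyloxy)-4-methoxyphenyl]-3-hydroxy-6,8-dimethoxychroman-4-one (racemic, mixture of 2,3-cis and 2,3-trans)
Conditions: 3-benzyl-5-(2-hydroxyethyl)-4-methylthiazolium chloride (20 mol %), DBU (15 mol %), degassed t-BuOH–THF, 40 °C, Ar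
Reagents that add atoms: none
Why: The thiazol-2-ylidene freed from the salt by DBU should add to the ring A formyl carbon and, after proton transfer, give the Breslow intermediate, whose nucleophilic carbon (the future C4) attacks the very electrophilic alpha-aryloxy aldehyde carbon (the future C3); proton transfer and loss of the carbene then leave the alpha-hydroxy ketone. The closest known reaction type is the carbene-catalysed intramolecular crossed benzoin reaction of 2-(2-oxoalkoxy)benzaldehydes to 3-hydroxychroman-4-ones, together with carbene-catalysed acyloin cyclisations of dialdehydes. Ring C closes in a 6-exo-trig mode onto the C3 carbonyl. The new stereocentre C3 needs no control: the C2 aryl group should favour the 2,3-trans isomer with both substituents equatorial, the base can equilibrate C3 through the enediol, and both centres are erased in step 11. The selectivity that matters is which formyl group becomes the acyl donor, because a Breslow intermediate at C3 would carry the ring A aryloxide on the adjacent carbon and could expel it, which would break O1–C2. Three features work against that path: thiazolium-derived carbenes tend to take the aromatic aldehyde as donor in crossed aryl/alkyl acyloin reactions, the C3 aldehyde is alpha-branched between two bulky aryl groups and so a poor donor but an excellent acceptor, and the benzyl ethers leave ring A without a free phenol that could deactivate its formyl group as a phenoxide. Less base than azolium salt and exclusion of air should keep enolisation, aldol closure and oxidation of the Breslow intermediate low.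

Step 11
Reactants: 13 5,7-bis(benzyloxy)-2-[2,5-bis(benzyloxy)-4-methoxyphenyl]-3-hydroxy-6,8-dimethoxychroman-4-one (racemic, diastereomer mixture)
Product: 15 5,7-bis(benzyloxy)-2-[2,5-bis(benzyloxy)-4-methoxyphenyl]-3-hydroxy-6,8-dimethoxy-4H-chromen-4-one, via chroman-3,4-dione 14 (not isolated)
Conditions: Cu(OAc)2·H2O (2.2 equiv), AcOH–H2O (4:1), 80 °C, N2; then aqueous EDTA wash
Reagents that add atoms: none
Why: Oxidation of an acyloin to the 1,2-dione by divalent copper through the copper enediolate (the benzoin-to-benzil reaction type). Dione 14 has an acidic C2–H between aryl group, ring oxygen and carbonyl and should tautomerise at once to the 3-hydroxy-4-pyranone, which removes both stereocentres. A 4-hydroxy-3-ketone isomer, if present, would pass through the same enediol.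

Step 12
Reactants: 15 5,7-bis(benzyloxy)-2-[2,5-bis(benzyloxy)-4-methoxyphenyl]-3-hydroxy-6,8-dimethoxy-4H-chromen-4-one
Product: 16 5,7-bis(benzyloxy)-2-[2,5-bis(benzyloxy)-4-methoxyphenyl]-3,6,8-trimethoxy-4H-chromen-4-one
Conditions: MeI, K2CO3, acetone, reflux
Reagents that add atoms: iodomethane, CI
Why: Williamson methylation of the acidic enolic 3-OH; O5 and O7 are benzylated, so no other hydroxyl competes.

Step 13
Reactants: 16 5,7-bis(benzyloxy)-2-[2,5-bis(benzyloxy)-4-methoxyphenyl]-3,6,8-trimethoxy-4H-chromen-4-one
Product: 17 5,7,2',5'-tetrahydroxy-3,6,8,4'-tetramethoxyflavone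
Conditions: H2 (1 atm), 10 % Pd/C, EtOAc–MeOH, rt; filtration and concentration under N2
Reagents that add atoms: none
Why: Hydrogenolysis of the four aryl benzyl ethers over palladium; the tetrasubstituted C2=C3 bond of a 3-methoxychromone should not be reduced at atmospheric pressure. The hydroquinone of ring B is freed last and under hydrogen, which limits its oxidation.

## Compound list

1 | 2,4,6-trihydroxybenzaldehyde | O=Cc1c(O)cc(O)cc1O | starting material
2 | 4,6-bis(benzyloxy)-2-hydroxybenzaldehyde | O=Cc1c(O)cc(OCc2ccccc2)cc1OCc1ccccc1 | intermediate
3 | 4,6-bis(benzyloxy)-3,5-dibromo-2-hydroxybenzaldehyde | O=Cc1c(O)c(Br)c(OCc2ccccc2)c(Br)c1OCc1ccccc1 | intermediate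
4 | 4,6-bis(benzyloxy)-2-hydroxy-3,5-dimethoxybenzaldehyde | O=Cc1c(O)c(OC)c(OCc2ccccc2)c(OC)c1OCc1ccccc1 | intermediate
5 | methoxyhydroquinone (2-methoxybenzene-1,4-diol) | COc1cc(O)ccc1O | starting material
6 | 1,4-bis(benzyloxy)-2-methoxybenzene | COc1cc(OCc2ccccc2)ccc1OCc1ccccc1 | intermediate
7 | ethyl glyoxylate | CCOC(=O)C=O | starting material
8 | ethyl 2-[2,5-bis(benzyloxy)-4-methoxyphenyl]-2-hydroxyacetate (racemic) | CCOC(=O)C(O)c1cc(OCc2ccccc2)c(OC)cc1OCc1ccccc1 | intermediate
9 | ethyl 2-[2,5-bis(benzyloxy)-4-methoxyphenyl]-2-bromoacetate (racemic) | CCOC(=O)C(Br)c1cc(OCc2ccccc2)c(OC)cc1OCc1ccccc1 | intermediate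
10 | ethyl 2-[3,5-bis(benzyloxy)-2-formyl-4,6-dimethoxyphenoxy]-2-[2,5-bis(benzyloxy)-4-methoxyphenyl]acetate (racemic) | CCOC(=O)C(Oc1c(C=O)c(OCc2ccccc2)c(OC)c(OCc2ccccc2)c1OC)c1cc(OCc2ccccc2)c(OC)cc1OCc1ccccc1 | intermediate
11 | 2-[3,5-bis(benzyloxy)-2-(hydroxymethyl)-4,6-dimethoxyphenoxy]-2-[2,5-bis(benzyloxy)-4-methoxyphenyl]ethan-1-ol (racemic) | OCC(Oc1c(CO)c(OCc2ccccc2)c(OC)c(OCc2ccccc2)c1OC)c1cc(OCc2ccccc2)c(OC)cc1OCc1ccccc1 | intermediate
12 | 4,6-bis(benzyloxy)-2-[1-(2,5-bis(benzyloxy)-4-methoxyphenyl)-2-oxoethoxy]-3,5-dimethoxybenzaldehyde (racemic) | O=CC(Oc1c(C=O)c(OCc2ccccc2)c(OC)c(OCc2ccccc2)c1OC)c1cc(OCc2ccccc2)c(OC)cc1OCc1ccccc1 | intermediate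
13 | 5,7-bis(benzyloxy)-2-[2,5-bis(benzyloxy)-4-methoxyphenyl]-3-hydroxy-6,8-dimethoxychroman-4-one (racemic, 2,3-cis/trans mixture) | COc1cc(OCc2ccccc2)c(cc1OCc1ccccc1)C1Oc2c(OC)c(OCc3ccccc3)c(OC)c(OCc3ccccc3)c2C(=O)C1O | intermediate
14 | 5,7-bis(benzyloxy)-2-[2,5-bis(benzyloxy)-4-methoxyphenyl]-6,8-dimethoxychroman-3,4-dione (racemic, not isolated) | COc1cc(OCc2ccccc2)c(cc1OCc1ccccc1)C1Oc2c(OC)c(OCc3ccccc3)c(OC)c(OCc3ccccc3)c2C(=O)C1=O | intermediate
15 | 5,7-bis(benzyloxy)-2-[2,5-bis(benzyloxy)-4-methoxyphenyl]-3-hydroxy-6,8-dimethoxy-4H-chromen-4-one | COc1cc(OCc2ccccc2)c(cc1OCc1ccccc1)-c1oc2c(OC)c(OCc3ccccc3)c(OC)c(OCc3ccccc3)c2c(=O)c1O | intermediate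
16 | 5,7-bis(benzyloxy)-2-[2,5-bis(benzyloxy)-4-methoxyphenyl]-3,6,8-trimethoxy-4H-chromen-4-one | COc1cc(OCc2ccccc2)c(cc1OCc1ccccc1)-c1oc2c(OC)c(OCc3ccccc3)c(OC)c(OCc3ccccc3)c2c(=O)c1OC | intermediate
17 | 5,7,2',5'-tetrahydroxy-3,6,8,4'-tetramethoxyflavone | COc1cc(O)c(-c2oc3c(OC)c(O)c(OC)c(O)c3c(=O)c2OC)cc1O | target

## Step count and least certain steps

Total: 13 steps (14 is formed and consumed within step 11). Longest linear sequence: 10 steps (1 to 17 through steps 1–3 and 7–13; the branch from 5 through steps 4–13 is equally long).

Step 10 (key step).
- What may go wrong: the carbene may engage the C3 formyl group instead of the ring A formyl group, which is hindered by two ortho oxygen substituents. The resulting acyl-anion equivalent has the ring A aryloxide on the adjacent carbon, and its expulsion (an internal redox fragmentation of O1–C2) would compete with ring closure. Base-induced enolisation of the alpha-aryl aldehyde followed by aldol closure onto the ring A formyl group to a five-membered ring is a second competing process.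
- Fallback: it sets out from 12 and forms the same C3–C4 bond reductively without any acyl-anion equivalent. SmI2 in THF with t-BuOH at −78 °C should reduce the conjugated ring A formyl group to a ketyl, which adds to the C3 aldehyde in a 6-exo pinacol cyclisation to give 5,7-bis(benzyloxy)-2-[2,5-bis(benzyloxy)-4-methoxyphenyl]-6,8-dimethoxychroman-3,4-diol F1. Swern oxidation of both carbinols (DMSO, (COCl)2, Et3N, −78 °C) should give dione 14, which tautomerises, so the route is rejoined at 15.

Step 5.
- What may go wrong: over-reaction, in which the new electron-rich benzylic carbinol ionises under the Lewis acid and alkylates a second molecule of 6 to a diarylacetate; loss of benzyl groups to the Lewis acid is also possible.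
- Fallback: it sets out from 6 and builds the same C1'–C2 bond through an aryl anion. Bromination with NBS para to the methoxy group should give 1,4-bis(benzyloxy)-2-bromo-5-methoxybenzene F2. Bromine–lithium exchange with n-BuLi at −78 °C and acylation with excess diethyl oxalate should give ethyl 2-[2,5-bis(benzyloxy)-4-methoxyphenyl]-2-oxoacetate F3. Reduction of the ketone with NaBH4 in EtOH at 0 °C returns to the route at 8.

Step 3.
- What may go wrong: reductive loss of bromine, or incomplete exchange at the C5 bromide, which is shielded by two benzyloxy groups.
- Fallback: it sets out from 1 and reverses the order of events, so that every bromide sits next to a phenoxide and no benzyl bulk is present. Dibromination of 1 with NBS should give 3,5-dibromo-2,4,6-trihydroxybenzaldehyde F4. Exchange with NaOMe and CuBr in DMF should give 2,4,6-trihydroxy-3,5-dimethoxybenzaldehyde F5. Selective dibenzylation as in step 1 (BnBr, K2CO3, DMF) returns to the route at 4.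

Step 7.
- What may go wrong: slow substitution at the hindered, hydrogen-bonded phenoxide would give the carbonate base time to deprotonate the product at C2 and close it onto the ring A formyl group (aldol, benzofuran-type), or to consume the labile bromide by hydrolysis.
- Fallback: it sets out from 4 and 8 and joins them without base by a Mitsunobu etherification (PPh3, DIAD, THF, 0 °C to rt). This is acceptable because C2 is racemic, and it rejoins the route at 10 without any new compound.

## Further compounds

F1 | step 10 | 5,7-bis(benzyloxy)-2-[2,5-bis(benzyloxy)-4-methoxyphenyl]-6,8-dimethoxychroman-3,4-diol (racemic, diastereomer mixture) | COc1cc(OCc2ccccc2)c(cc1OCc1ccccc1)C1Oc2c(OC)c(OCc3ccccc3)c(OC)c(OCc3ccccc3)c2C(O)C1O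
F2 | step 5 | 1,4-bis(benzyloxy)-2-bromo-5-methoxybenzene | COc1cc(OCc2ccccc2)c(Br)cc1OCc1ccccc1
F3 | step 5 | ethyl 2-[2,5-bis(benzyloxy)-4-methoxyphenyl]-2-oxoacetate | CCOC(=O)C(=O)c1cc(OCc2ccccc2)c(OC)cc1OCc1ccccc1
F4 | step 3 | 3,5-dibromo-2,4,6-trihydroxybenzaldehyde | O=Cc1c(O)c(Br)c(O)c(Br)c1O
F5 | step 3 | 2,4,6-trihydroxy-3,5-dimethoxybenzaldehyde | O=Cc1c(O)c(OC)c(O)c(OC)c1O
F0 | step 7 | none | none
A1 | alternative 1 | 5,7-bis(benzyloxy)-2-(2-hydroxy-4,5-dimethoxyphenyl)-3,6,8-trimethoxy-4H-chromen-4-one | COc1cc(O)c(cc1OC)-c1oc2c(OC)c(OCc3ccccc3)c(OC)c(OCc3ccccc3)c2c(=O)c1OC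
A2 | alternative 1 | 5,7-bis(benzyloxy)-2-ethynyl-3,6,8-trimethoxy-4H-chromen-4-one | C#Cc1oc2c(OC)c(OCc3ccccc3)c(OC)c(OCc3ccccc3)c2c(=O)c1OC
A3 | alternative 1 | pentacarbonyl[methoxy(1-methoxyethenyl)carbene]chromium | COC(=[Cr](=C=O)(=C=O)(=C=O)(=C=O)=C=O)C(=C)OC
A4 | alternative 2 | 2-[2,5-bis(benzyloxy)-4-methoxyphenyl]-5,7-dihydroxy-6,8-dimethoxy-4H-chromen-4-one | COc1cc(OCc2ccccc2)c(cc1OCc1ccccc1)-c1cc(=O)c2c(O)c(OC)c(O)c(OC)c2o1
A5 | alternative 2 | 2-iodo-4,6-dimethoxybenzene-1,3,5-triyl triacetate | CC(=O)Oc1c(I)c(OC(C)=O)c(OC)c(OC(C)=O)c1OC
A6 | alternative 2 | 1,4-bis(benzyloxy)-2-ethynyl-5-methoxybenzene | C#Cc1cc(OCc2ccccc2)c(OC)cc1OCc1ccccc1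
A7 | alternative 2 | carbon monoxide | [C-]#[O+]
A8 | alternative 3 | 7-(benzyloxy)-2-[2,5-bis(benzyloxy)-4-methoxyphenyl]-5-bromo-3,6,8-trimethoxy-4H-chromen-4-one | COc1cc(OCc2ccccc2)c(cc1OCc1ccccc1)-c1oc2c(OC)c(OCc3ccccc3)c(OC)c(Br)c2c(=O)c1OC
A9 | alternative 3 | 1-[4-(benzyloxy)-2,6-dibromo-3,5-dimethoxyphenyl]-3-[2,5-bis(benzyloxy)-4-methoxyphenyl]-2-methoxypropane-1,3-dione (racemic) | COC(C(=O)c1c(Br)c(OC)c(OCc2ccccc2)c(OC)c1Br)C(=O)c1cc(OCc2ccccc2)c(OC)cc1OCc1ccccc1
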